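(Readings and results come from a simulation with constants of no real substance, noise included.)

How slow is this reaction against the hours you give it? Settle that first for the flask below.

| flask | substrate | remark | time |
|---|---|---|---|
| south-east | 2 M | run made earlier |  |
| flask | 3.0 M |  | 10 h |

south-east run (percent of the substrate charged)

| time / h | substrate / % | target / % |
|---|---|---|
| 0.833 | 12.1 | 5.4 |
| 2.50 | 3.9 | 1.2 |
| 4.00 | 4.0 | 2.6 |
| 6.00 | 3.6 | 0.6 |
| 10.0 | 5.3 | 1.0 |
| 12.0 | 2.2 | 2.6 |

(scatter of a reading: 1 percentage point)

- the reaction counts as stopped when no species that holds the substrate changes by six tenths of a point or more over the second half of the time

1. the state of affairs at 10 h: stopped, and by what, or still going (all of the substrate has reacted / forward and back rates have come level / it is still moving)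
2. conversion of substrate at 10 h
3. amount of target at 10 h, in percent of the substrate charged

In the south-east run the substrate stops falling after its first reading: from 2.50 h on, its fraction of the charge scatters around 3.80%, above the scatter of 1 percentage point. So a gap to a level is closing, and the first reading gives that gap's half-life (the relaxation half-life), with the scatter of one reading in it:

half-life = 0.833 h × ln(2) / ln(96.2% / 8.30%) = 0.236 h

N = 10 h / 0.236 h = 42.4

This N, the number of half-lives of the gap that fit into the asked time, is my one number. Each half-life halves the gap, so the flask should reach its level long before 10 h.

Is one number enough? For the charge, it looks so: from the south-east run to this flask it rises by a factor 1.50, and a half-life stretched by that factor, which is a supposition of mine, still leaves N at 28.3. For the level, no: N says that the flask stops, not where. I carry the level read in the south-east run over to this flask, which gives an estimated conversion of 96.2%.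

The forecast, holding that “equilibrium is long reached”, says forward and back rates have come level, with conversion 96.3%, 0.1 points from mine, and target 1.6%.

The flask gives forward and back rates have come level, with conversion 97.1% and target 1.57%.

    substrate ⇌ target (K = 0.550, k = 0.00650 /s)
    substrate ⇌ isomer of the product (K = 33.0, k = 0.00100 /s)
    substrate ⇌ third isomer (K = 0.390, k = 0.00860 /s)

Over the second half of the time, no share in this flask moved by more than 0.0059 points. The time to 90% of the conversion in this flask, 0.815 h, holds 3.46 of the half-lives behind N, and by my reckoning that many halvings leave 9.08% of the gap open. Now read the same charge at 15 h: N becomes 63.6, so the level should stay put. That flask gives conversion 97.1% and target 1.57%.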